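The readings were computed for substances that don't exist; the scatter is artificial.

Late in the west run, double product falls pseudo-first-order, from 29.5% at 10.0 min to 9.4% at 25.0 min, a half-life of 9.09 min. In the south-east run, double product and starting material together read 12.0% at 120 min, yet double is still falling, which suggests that mono adduct has an exit without coupling partner.

all flasks: starting material 0.059 M

| charge | coupling partner | remark | time |
|---|---|---|---|
| south-east | 1.2 equiv | run made earlier |  |
| west | 3.7 equiv | run made earlier |  |
| noon | 0.800 equiv |  | 3.0 h |
| midnight | 2.50 equiv |  | 3.0 h |

| run | time / min | double product / % | starting material / % |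
|---|---|---|---|
| south-east | 20.0 | 14.7 | 10.2 |
| south-east | 40.0 | 12.5 | 6.3 |
| south-east | 50.0 | 12.1 | 4.4 |
| south-east | 80.0 | 12.2 | 3.1 |
| south-east | 90.0 | 11.9 | 2.7 |
| south-east | 120 | 10.3 | 1.7 |
| west | 10.0 | 29.5 | 0 |
| west | 15.0 | 19.3 | 0 |
| west | 25.0 | 9.4 | 0 |
| west | 40.0 | 3.7 | 0.1 |
| west | 50.0 | 2.0 | 0.3 |
| west | 80.0 | 0.1 | 0.1 |
| west | 120 | 0 | 0.4 |

(each reading ± 0.5 percentage points)

- which of these holds the largest part of the starting material at the end of noon (double product / starting material / tris adduct / mono adduct)
- which of these holds the largest part of the starting material at the end of midnight (double product / starting material / tris adduct / mono adduct)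
- amount of double product at the end of midnight, in percent of the starting material charged

Midnight has two extremes. If mono never leaks, each starting material wants 3 equiv, so 2.50 equiv strands 50.0% as double. If all of it leaks, the demand is 1 equiv and double never forms. Partner survives once the leaked share exceeds 25.0%.

Run back to zero time, the west line gives about 63.2% ever reaching double. Taking the partner level as the charge less one equiv, this reckoning reads the split level h, the partner level at which mono leaks as much as it goes on:

h = 1.57 equiv

leaked share = h / (h + level) = 51.1% at midnight

The share is above 25.0%, so demand is 1.98 equiv and partner is spare. Scaling the west half-life by spare partner gives 25.0 min, short against 3.0 h, so n is about 0.333%, with tris adduct largest. At noon, at least 20.0% of the starting material stays unreacted, with partner the limiting reagent. That floor does not pick the largest pool by itself, but the noon partner charge of 0.800 equiv lies below h, so by this reckoning mono leaks faster than it goes on to double. On the assumption that mono drains away within 3.0 h, this reckoning picks starting material for noon.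

The forecast says mono adduct, tris adduct and n = 35% (14% to 50%), on the ground “Partner then runs out near 50% double and 50% tris”.

The flask gives starting material at noon (28.2%), tris adduct at midnight (43.7%) and n = 0.144%.

    coupling partner + double product → tris adduct + by-product (k = 0.781 /M/min)
    starting material + coupling partner → mono adduct + by-product (k = 6.21 /M/min)
    double product + by-product → side product A (k = 0.0155 /M/min)
    mono adduct → side product B (k = 0.202 /min)
    coupling partner + mono adduct → double product + by-product (k = 2.09 /M/min)

In midnight at the asked time, 24% of the partner charge remains. The half-life of double product by its step to tris adduct stands at 0.41 h there, short against 3.0 h. Side product B there holds 54.5%, against the leaked share of 51.1%. In the flask like midnight but with 10.0 equiv, the split level gives a leaked share of 14.9%, and side product B stands at 16.0%.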